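## Retrosynthetic overview

1. Target 47 ⇐ desilylation and debenzylation of 45 ⇐ C7 deoxygenation of aldol adduct 43 ⇐ key intermolecular aldol of the lithium enolate of east lactone 27 with west aldehyde 41 (makes the C7–C8 bond, 3,4‑trans).
2. Aldehyde 41 ⇐ Evans syn‑aldol of aryloxyacetyl imide 32 with O‑benzylvanillin 9 (sets C8''), reduction, Mitsunobu inversion at C7'' (threo → erythro), ArBr → ArCHO.
3. Lactone 27 ⇐ Evans alkylation of succinate imide 23 with benzylic bromide 19, LiBH4, lactonisation.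
4. Bromide 19 ⇐ trans‑dihydrobenzofuran 14 ⇐ Evans syn‑aldol of arylacetyl imide 8 with 9 (sets C3), reduction, deallylation, acid‑mediated ring closure.
5. Ring order: dihydrobenzofuran first, γ‑butyrolactone second; no ring is formed after the fragment union.

Assumption: 9, 20, 28 and both antipodes of 4‑benzyloxazolidin‑2‑one are bought; adduct 43 is carried on as a mixture of carbinol epimers because that centre is removed in step 30.

Shorthand used in names: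
- DBF = (2S,3R)‑2‑[4‑(benzyloxy)‑3‑methoxyphenyl]‑3‑{[(tert‑butyldiphenylsilyl)oxy]methyl}‑7‑methoxy‑2,3‑dihydrobenzofuran‑5‑yl
- ETH = (1R,2S)‑1‑[4‑(benzyloxy)‑3‑methoxyphenyl]‑1,3‑bis[(tert‑butyldimethylsilyl)oxy]propan‑2‑yl

## Route

### East fragment (steps 1–17)

Step 1
Reactants: 1 5‑bromo‑2‑hydroxy‑3‑methoxybenzaldehyde
Product: 2 2‑(allyloxy)‑5‑bromo‑3‑methoxybenzaldehyde
Conditions: allyl bromide, K2CO3, DMF, 50 °C
Reagents that add atoms: allyl bromide C=CCBr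
Why: Williamson etherification masks the phenol as an allyl ether that lasts until the neutral Pd(0) release in step 8.

Step 2
Reactants: 2 2‑(allyloxy)‑5‑bromo‑3‑methoxybenzaldehyde
Product: 3 2‑(allyloxy)‑5‑bromo‑1‑methoxy‑3‑(2‑methoxyethenyl)benzene (E/Z mixture)
Conditions: MeOCH2PPh3Cl, KOtBu, THF, 0 °C → rt
Reagents that add atoms: (methoxymethyl)triphenylphosphonium chloride [Cl-].COC[P+](c1ccccc1)(c1ccccc1)c1ccccc1
Why: Wittig methoxymethylenation adds the carbon that becomes the CH2OH carbon of the dihydrobenzofuran.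

Step 3
Reactants: 3 enol ether
Product: 4 2‑[2‑(allyloxy)‑5‑bromo‑3‑methoxyphenyl]acetaldehyde
Conditions: 2 M HCl, THF, 50 °C
Reagents that add atoms: water O
Why: Acid hydrolysis of the enol ether through its oxocarbenium ion gives the arylacetaldehyde, which is used crude.

Step 4
Reactants: 4 arylacetaldehyde
Product: 5 2‑[2‑(allyloxy)‑5‑bromo‑3‑methoxyphenyl]acetic acid
Conditions: NaClO2, NaH2PO4, 2‑methyl‑2‑butene, t‑BuOH/H2O, 0 °C → rt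
Reagents that add atoms: sodium chlorite [Na+].[O-]Cl=O
Why: Pinnick oxidation converts the aldehyde to the acid without touching the allyl ether or the aryl bromide.

Step 5
Reactants: 5 arylacetic acid; 6 (S)‑4‑benzyloxazolidin‑2‑one
Product: 8 (S)‑3‑{2‑[2‑(allyloxy)‑5‑bromo‑3‑methoxyphenyl]acetyl}‑4‑benzyloxazolidin‑2‑one, via mixed pivalic anhydride 7 (not isolated)
Conditions: PivCl, Et3N, THF, −20 °C; then 6, LiCl, −20 °C → rt
Reagents that add atoms: none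
Why: LiCl‑assisted N‑acylation of the Evans auxiliary through the mixed anhydride gives the aldol substrate.

Step 6
Reactants: 8 arylacetyl imide; 9 4‑(benzyloxy)‑3‑methoxybenzaldehyde
Product: 11 (S)‑3‑{(2S,3S)‑2‑[2‑(allyloxy)‑5‑bromo‑3‑methoxyphenyl]‑3‑[4‑(benzyloxy)‑3‑methoxyphenyl]‑3‑hydroxypropanoyl}‑4‑benzyloxazolidin‑2‑one, via Z‑dibutylboron enolate 10 (not isolated)
Conditions: Bu2BOTf, iPr2NEt, CH2Cl2, −78 → 0 °C; then 9, −78 → 0 °C; pH 7 buffer/MeOH/30% H2O2, 0 °C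
Reagents that add atoms: none
Why: Evans syn‑aldol through the Zimmerman–Traxler chair of the Z‑boron enolate, in which the (S)‑auxiliary fixes C2 as S (the later ring C3).

Step 7
Reactants: 11 syn‑aldol imide
Product: 12 (1S,2R)‑2‑[2‑(allyloxy)‑5‑bromo‑3‑methoxyphenyl]‑1‑[4‑(benzyloxy)‑3‑methoxyphenyl]propane‑1,3‑diol
Conditions: LiBH4, MeOH (1.1 equiv), THF, 0 °C
Reagents that add atoms: none
Why: Reductive cleavage of the imide gives the primary alcohol and returns the auxiliary without epimerising the α‑aryl centre.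

Step 8
Reactants: 12 allyl ether diol
Product: 13 (1S,2R)‑1‑[4‑(benzyloxy)‑3‑methoxyphenyl]‑2‑(5‑bromo‑2‑hydroxy‑3‑methoxyphenyl)propane‑1,3‑diol
Conditions: Pd(PPh3)4 (5 mol%), morpholine, THF, rt
Reagents that add atoms: none
Why: Tsuji–Trost deallylation frees the phenol under neutral conditions that leave the benzyl ether and the aryl bromide alone.

Step 9
Reactants: 13 phenol diol
Product: 14 [(2S,3R)‑2‑[4‑(benzyloxy)‑3‑methoxyphenyl]‑5‑bromo‑7‑methoxy‑2,3‑dihydrobenzofuran‑3‑yl]methanol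
Conditions: p‑TsOH·H2O (10 mol%), CH2Cl2 (0.02 M), rt
Reagents that add atoms: none
Why: Acid ionises the p‑benzyloxybenzylic alcohol and the phenol traps the cation 5‑exo (SN1 cyclodehydration), reversibly, so the fixed C3 (R) steers C2 to the favoured 2,3‑trans (2S) isomer.

Step 10
Reactants: 14 dihydrobenzofuran alcohol
Product: 15 DBF bromide, that is {[(2S,3R)‑2‑[4‑(benzyloxy)‑3‑methoxyphenyl]‑5‑bromo‑7‑methoxy‑2,3‑dihydrobenzofuran‑3‑yl]methoxy}(tert‑butyl)diphenylsilane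
Conditions: TBDPSCl, imidazole, DMF, rt
Reagents that add atoms: tert‑butyl(chloro)diphenylsilane CC(C)(C)[Si](Cl)(c1ccccc1)c1ccccc1
Why: Silylation gives a primary TBDPS ether that survives BuLi, hydride, enolate, radical and TFA steps.

Step 11
Reactants: 15 DBF bromide
Product: 17 DBF‑carbaldehyde, via DBF‑lithium 16 (not isolated)
Conditions: n‑BuLi, THF, −78 °C; DMF, −78 → 0 °C; then H2O
Reagents that add atoms: N,N‑dimethylformamide CN(C)C=O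
Why: Bromine–lithium exchange is faster than any deprotonation at −78 °C and the aryllithium is formylated by DMF (Bouveault).

Step 12
Reactants: 17 DBF‑carbaldehyde
Product: 18 DBF‑methanol
Conditions: NaBH4, MeOH/THF, 0 °C
Reagents that add atoms: none
Why: Borohydride reduction of the aryl aldehyde to the benzylic alcohol.

Step 13
Reactants: 18 DBF‑methanol
Product: 19 DBF‑methyl bromide
Conditions: CBr4, PPh3, CH2Cl2, 0 °C; used at once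
Reagents that add atoms: carbon tetrabromide BrC(Br)(Br)Br
Why: Appel bromination gives the reactive benzylic bromide under neutral conditions compatible with the silyl and benzyl ethers.

Step 14
Reactants: 20 4‑(tert‑butoxy)‑4‑oxobutanoic acid; 21 (R)‑4‑benzyloxazolidin‑2‑one
Product: 23 tert‑butyl 4‑[(R)‑4‑benzyl‑2‑oxooxazolidin‑3‑yl]‑4‑oxobutanoate, via mixed pivalic anhydride 22 (not isolated)
Conditions: PivCl, Et3N, THF, −20 °C; then 21, LiCl, −20 °C → rt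
Reagents that add atoms: none
Why: N‑acylation of the auxiliary gives a succinate in which only the imide α‑CH2 is enolised.

Step 15
Reactants: 23 succinate imide; 19 DBF‑methyl bromide
Product: 25 tert‑butyl (3R)‑4‑[(R)‑4‑benzyl‑2‑oxooxazolidin‑3‑yl]‑3‑(DBF‑methyl)‑4‑oxobutanoate, via sodium Z‑enolate 24 (not isolated)
Conditions: NaHMDS, THF, −78 °C; then 19, −78 → −40 °C
Reagents that add atoms: none
Why: Evans alkylation of the chelated Z‑enolate, attacked anti to the auxiliary benzyl group, sets the 3R centre (the later lactone C4).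

Step 16
Reactants: 25 alkylated imide
Product: 26 tert‑butyl (3R)‑3‑(DBF‑methyl)‑4‑hydroxybutanoate
Conditions: LiBH4, MeOH (1.1 equiv), THF, 0 °C
Reagents that add atoms: none
Why: LiBH4 reduces the imide chemoselectively and leaves the tert‑butyl ester intact.

Step 17
Reactants: 26 hydroxy ester
Product: 27 (R)‑4‑(DBF‑methyl)dihydrofuran‑2(3H)‑one
Conditions: TFA, CH2Cl2, 0 °C → rt
Reagents that add atoms: none
Why: Acidolysis of the tert‑butyl ester and spontaneous γ‑lactonisation give the (R)‑β‑substituted butyrolactone without touching the stereocentre.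

### West fragment (steps 18–27)

Step 18
Reactants: 28 4‑bromo‑2‑methoxyphenol
Product: 29 ethyl 2‑(4‑bromo‑2‑methoxyphenoxy)acetate
Conditions: ethyl bromoacetate, K2CO3, acetone, reflux
Reagents that add atoms: ethyl bromoacetate CCOC(=O)CBr
Why: Williamson etherification installs the two carbons that become C8'' and C9''.

Step 19
Reactants: 29 ethyl ester
Product: 30 2‑(4‑bromo‑2‑methoxyphenoxy)acetic acid
Conditions: LiOH·H2O, THF/H2O, rt; then 1 M HCl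
Reagents that add atoms: lithium hydroxide [Li+].[OH-]
Why: Saponification gives the acid needed for auxiliary attachment.

Step 20
Reactants: 30 aryloxyacetic acid; 21 (R)‑4‑benzyloxazolidin‑2‑one
Product: 32 (R)‑4‑benzyl‑3‑[2‑(4‑bromo‑2‑methoxyphenoxy)acetyl]oxazolidin‑2‑one, via mixed pivalic anhydride 31 (not isolated)
Conditions: PivCl, Et3N, THF, −20 °C; then 21, LiCl, −20 °C → rt
Reagents that add atoms: none
Why: N‑acylation through the mixed anhydride gives the glycolate‑type Evans imide.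

Step 21
Reactants: 32 aryloxyacetyl imide; 9 4‑(benzyloxy)‑3‑methoxybenzaldehyde
Product: 34 (R)‑4‑benzyl‑3‑{(2R,3S)‑3‑[4‑(benzyloxy)‑3‑methoxyphenyl]‑2‑(4‑bromo‑2‑methoxyphenoxy)‑3‑hydroxypropanoyl}oxazolidin‑2‑one, via Z‑dibutylboron enolate 33 (not isolated)
Conditions: Bu2BOTf, iPr2NEt, CH2Cl2, −78 → 0 °C; then 9, −78 → 0 °C; pH 7 buffer/MeOH/30% H2O2, 0 °C
Reagents that add atoms: none
Why: Evans syn‑aldol of the aryloxyacetyl Z‑boron enolate, in which the (R)‑auxiliary sets C2 as R (8''S after reduction) and the closed transition state gives the syn (threo) carbinol.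

Step 22
Reactants: 34 syn‑aldol imide
Product: 35 (1S,2S)‑1‑[4‑(benzyloxy)‑3‑methoxyphenyl]‑2‑(4‑bromo‑2‑methoxyphenoxy)propane‑1,3‑diol
Conditions: LiBH4, MeOH (1.1 equiv), THF, 0 °C
Reagents that add atoms: none
Why: Reductive removal of the auxiliary gives the threo diol with both centres intact.

Step 23
Reactants: 35 threo diol
Product: 36 (1S,2S)‑1‑[4‑(benzyloxy)‑3‑methoxyphenyl]‑2‑(4‑bromo‑2‑methoxyphenoxy)‑3‑[(tert‑butyldimethylsilyl)oxy]propan‑1‑ol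
Conditions: TBSCl (1.05 equiv), imidazole, CH2Cl2, 0 °C
Reagents that add atoms: tert‑butyl(chloro)dimethylsilane CC(C)(C)[Si](C)(C)Cl
Why: The primary hydroxyl is silylated selectively over the hindered secondary benzylic one.

Step 24
Reactants: 36 threo mono‑silyl ether
Product: 37 (1R,2S)‑1‑[4‑(benzyloxy)‑3‑methoxyphenyl]‑2‑(4‑bromo‑2‑methoxyphenoxy)‑3‑[(tert‑butyldimethylsilyl)oxy]propyl 4‑nitrobenzoate
Conditions: 4‑nitrobenzoic acid, PPh3, DIAD, toluene, 0 °C → rt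
Reagents that add atoms: 4‑nitrobenzoic acid OC(=O)c1ccc(cc1)[N+](=O)[O-]
Why: Mitsunobu esterification inverts the benzylic carbinol by SN2 (1S → 1R), turning the threo aldol product into the required erythro series.

Step 25
Reactants: 37 4‑nitrobenzoate
Product: 38 (1R,2S)‑1‑[4‑(benzyloxy)‑3‑methoxyphenyl]‑2‑(4‑bromo‑2‑methoxyphenoxy)‑3‑[(tert‑butyldimethylsilyl)oxy]propan‑1‑ol
Conditions: K2CO3 (cat.), MeOH/THF, rt
Reagents that add atoms: none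
Why: Transesterification with methanol removes the activated ester with retention at C1.

Step 26
Reactants: 38 erythro alcohol
Product: 39 [(1R,2S)‑1‑[4‑(benzyloxy)‑3‑methoxyphenyl]‑2‑(4‑bromo‑2‑methoxyphenoxy)propane‑1,3‑diyl]bis(oxy)bis[tert‑butyl(dimethyl)silane], that is ETH 4‑bromo‑2‑methoxyphenyl ether
Conditions: TBSOTf, 2,6‑lutidine, CH2Cl2, 0 °C
Reagents that add atoms: tert‑butyldimethylsilyl trifluoromethanesulfonate CC(C)(C)[Si](C)(C)OS(=O)(=O)C(F)(F)F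
Why: Silyl triflate caps the hindered benzylic hydroxyl so that no acidic proton remains for the organolithium and enolate steps.

Step 27
Reactants: 39 bis‑silyl aryl bromide
Product: 41 3‑methoxy‑4‑(ETH‑oxy)benzaldehyde, via aryllithium 40 (not isolated)
Conditions: n‑BuLi, THF, −78 °C; DMF, −78 → 0 °C; then H2O
Reagents that add atoms: N,N‑dimethylformamide CN(C)C=O
Why: Bromine–lithium exchange followed by DMF formylation gives the aldehyde partner for the union.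

### Union and endgame (steps 28–32)

Step 28
Reactants: 27 east lactone; 41 west aldehyde
Product: 43 (3S,4R)‑4‑(DBF‑methyl)‑3‑{hydroxy[3‑methoxy‑4‑(ETH‑oxy)phenyl]methyl}dihydrofuran‑2(3H)‑one (mixture of carbinol epimers), via lithium enolate 42 (not isolated)
Conditions: LDA (1.1 equiv), THF, −78 °C; then 41, −78 °C; AcOH quench at −78 °C
Reagents that add atoms: none
Why: Intermolecular aldol addition of the lactone enolate to the non‑enolisable aldehyde occurs anti to the C4 substituent and fixes the 3,4‑trans ring relationship.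

Step 29
Reactants: 43 aldol adduct
Product: 44 O‑{[(3S,4R)‑4‑(DBF‑methyl)‑2‑oxotetrahydrofuran‑3‑yl][3‑methoxy‑4‑(ETH‑oxy)phenyl]methyl} O‑phenyl thionocarbonate
Conditions: PhOC(S)Cl, pyridine, DMAP (cat.), CH2Cl2, 0 °C → rt
Reagents that add atoms: O‑phenyl chlorothionoformate S=C(Cl)Oc1ccccc1
Why: Thioacylation of the only free hydroxyl prepares the Barton–McCombie deoxygenation under mildly basic conditions.

Step 30
Reactants: 44 thionocarbonate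
Product: 45 (3R,4R)‑4‑(DBF‑methyl)‑3‑[3‑methoxy‑4‑(ETH‑oxy)benzyl]dihydrofuran‑2(3H)‑one
Conditions: Bu3SnH, AIBN (cat.), toluene, 80 °C
Reagents that add atoms: none
Why: Barton–McCombie radical deoxygenation through the benzylic radical removes the carbinol oxygen and leaves the ring stereocentres, benzyl ethers and silyl ethers untouched.

Step 31
Reactants: 45 protected lignan
Product: 46 (3R,4R)‑3‑[4‑{[(1R,2S)‑1‑[4‑(benzyloxy)‑3‑methoxyphenyl]‑1,3‑dihydroxypropan‑2‑yl]oxy}‑3‑methoxybenzyl]‑4‑{[(2S,3R)‑2‑[4‑(benzyloxy)‑3‑methoxyphenyl]‑3‑(hydroxymethyl)‑7‑methoxy‑2,3‑dihydrobenzofuran‑5‑yl]methyl}dihydrofuran‑2(3H)‑one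
Conditions: TBAF, AcOH (1:1), THF, rt → 40 °C
Reagents that add atoms: none
Why: Buffered fluoride removes the two TBS ethers and the TBDPS ether without opening or epimerising the trans lactone.

Step 32
Reactants: 46 dibenzyl ether triol
Product: 47 CNP0298853.1, (3R,4R)‑3‑[4‑{[(1R,2S)‑1,3‑dihydroxy‑1‑(4‑hydroxy‑3‑methoxyphenyl)propan‑2‑yl]oxy}‑3‑methoxybenzyl]‑4‑{[(2S,3R)‑2‑(4‑hydroxy‑3‑methoxyphenyl)‑3‑(hydroxymethyl)‑7‑methoxy‑2,3‑dihydrobenzofuran‑5‑yl]methyl}dihydrofuran‑2(3H)‑one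
Conditions: H2 (1 atm), 10% Pd/C, EtOAc/MeOH, rt, stopped at full conversion
Reagents that add atoms: none
Why: Hydrogenolysis of the two phenolic benzyl ethers is much faster than cleavage of the benzylic alcohol or the dihydrobenzofuran C–O bond under neutral conditions.

## Compound list

1 | 5‑bromo‑2‑hydroxy‑3‑methoxybenzaldehyde | COc1cc(Br)cc(C=O)c1O | starting material
2 | 2‑(allyloxy)‑5‑bromo‑3‑methoxybenzaldehyde | C=CCOc1c(C=O)cc(Br)cc1OC | intermediate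
3 | 2‑(allyloxy)‑5‑bromo‑1‑methoxy‑3‑(2‑methoxyethenyl)benzene (E/Z) | C=CCOc1c(C=COC)cc(Br)cc1OC | intermediate
4 | 2‑[2‑(allyloxy)‑5‑bromo‑3‑methoxyphenyl]acetaldehyde | C=CCOc1c(CC=O)cc(Br)cc1OC | intermediate
5 | 2‑[2‑(allyloxy)‑5‑bromo‑3‑methoxyphenyl]acetic acid | C=CCOc1c(CC(=O)O)cc(Br)cc1OC | intermediate
6 | (S)‑4‑benzyloxazolidin‑2‑one | O=C1N[C@@H](Cc2ccccc2)CO1 | starting material
7 | mixed anhydride of 5 with pivalic acid | C=CCOc1c(CC(=O)OC(=O)C(C)(C)C)cc(Br)cc1OC | intermediate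
8 | (S)‑3‑{2‑[2‑(allyloxy)‑5‑bromo‑3‑methoxyphenyl]acetyl}‑4‑benzyloxazolidin‑2‑one | C=CCOc1c(CC(=O)N2[C@@H](Cc3ccccc3)COC2=O)cc(Br)cc1OC | intermediate
9 | 4‑(benzyloxy)‑3‑methoxybenzaldehyde | COc1cc(C=O)ccc1OCc1ccccc1 | starting material
10 | Z‑dibutylboron enolate of 8 | CCCCB(CCCC)O/C(=C\c1cc(Br)cc(OC)c1OCC=C)N1[C@@H](Cc2ccccc2)COC1=O | intermediate
11 | (S)‑3‑{(2S,3S)‑2‑[2‑(allyloxy)‑5‑bromo‑3‑methoxyphenyl]‑3‑[4‑(benzyloxy)‑3‑methoxyphenyl]‑3‑hydroxypropanoyl}‑4‑benzyloxazolidin‑2‑one | O=C1OC[C@H](Cc2ccccc2)N1C(=O)[C@@H](c1cc(Br)cc(OC)c1OCC=C)[C@H](O)c1ccc(OCc2ccccc2)c(OC)c1 | intermediate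
12 | (1S,2R)‑2‑[2‑(allyloxy)‑5‑bromo‑3‑methoxyphenyl]‑1‑[4‑(benzyloxy)‑3‑methoxyphenyl]propane‑1,3‑diol | OC[C@@H](c1cc(Br)cc(OC)c1OCC=C)[C@H](O)c1ccc(OCc2ccccc2)c(OC)c1 | intermediate
13 | (1S,2R)‑1‑[4‑(benzyloxy)‑3‑methoxyphenyl]‑2‑(5‑bromo‑2‑hydroxy‑3‑methoxyphenyl)propane‑1,3‑diol | OC[C@@H](c1cc(Br)cc(OC)c1O)[C@H](O)c1ccc(OCc2ccccc2)c(OC)c1 | intermediate
14 | [(2S,3R)‑2‑[4‑(benzyloxy)‑3‑methoxyphenyl]‑5‑bromo‑7‑methoxy‑2,3‑dihydrobenzofuran‑3‑yl]methanol | Brc1cc(OC)c2c(c1)[C@H](CO)[C@@H](c1ccc(OCc3ccccc3)c(OC)c1)O2 | intermediate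
15 | DBF bromide (TBDPS ether of 14) | Brc1cc(OC)c2c(c1)[C@H](CO[Si](c1ccccc1)(c1ccccc1)C(C)(C)C)[C@@H](c1ccc(OCc3ccccc3)c(OC)c1)O2 | intermediate
16 | DBF‑lithium | [Li]c1cc(OC)c2c(c1)[C@H](CO[Si](c1ccccc1)(c1ccccc1)C(C)(C)C)[C@@H](c1ccc(OCc3ccccc3)c(OC)c1)O2 | intermediate
17 | DBF‑carbaldehyde | O=Cc1cc(OC)c2c(c1)[C@H](CO[Si](c1ccccc1)(c1ccccc1)C(C)(C)C)[C@@H](c1ccc(OCc3ccccc3)c(OC)c1)O2 | intermediate
18 | DBF‑methanol | OCc1cc(OC)c2c(c1)[C@H](CO[Si](c1ccccc1)(c1ccccc1)C(C)(C)C)[C@@H](c1ccc(OCc3ccccc3)c(OC)c1)O2 | intermediate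
19 | DBF‑methyl bromide | BrCc1cc(OC)c2c(c1)[C@H](CO[Si](c1ccccc1)(c1ccccc1)C(C)(C)C)[C@@H](c1ccc(OCc3ccccc3)c(OC)c1)O2 | intermediate
20 | 4‑(tert‑butoxy)‑4‑oxobutanoic acid | CC(C)(C)OC(=O)CCC(=O)O | starting material
21 | (R)‑4‑benzyloxazolidin‑2‑one | O=C1N[C@H](Cc2ccccc2)CO1 | starting material
22 | mixed anhydride of 20 with pivalic acid | CC(C)(C)OC(=O)CCC(=O)OC(=O)C(C)(C)C | intermediate
23 | tert‑butyl 4‑[(R)‑4‑benzyl‑2‑oxooxazolidin‑3‑yl]‑4‑oxobutanoate | CC(C)(C)OC(=O)CCC(=O)N1[C@H](Cc2ccccc2)COC1=O | intermediate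
24 | sodium Z‑enolate of 23 | [Na+].[O-]/C(=C\CC(=O)OC(C)(C)C)N1[C@H](Cc2ccccc2)COC1=O | intermediate
25 | tert‑butyl (3R)‑4‑[(R)‑4‑benzyl‑2‑oxooxazolidin‑3‑yl]‑3‑(DBF‑methyl)‑4‑oxobutanoate | CC(C)(C)OC(=O)C[C@@H](Cc1cc(OC)c2c(c1)[C@H](CO[Si](c1ccccc1)(c1ccccc1)C(C)(C)C)[C@@H](c1ccc(OCc3ccccc3)c(OC)c1)O2)C(=O)N1[C@H](Cc2ccccc2)COC1=O | intermediate
26 | tert‑butyl (3R)‑3‑(DBF‑methyl)‑4‑hydroxybutanoate | CC(C)(C)OC(=O)C[C@@H](Cc1cc(OC)c2c(c1)[C@H](CO[Si](c1ccccc1)(c1ccccc1)C(C)(C)C)[C@@H](c1ccc(OCc3ccccc3)c(OC)c1)O2)CO | intermediate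
27 | (R)‑4‑(DBF‑methyl)dihydrofuran‑2(3H)‑one | O=C1C[C@@H](Cc2cc(OC)c3c(c2)[C@H](CO[Si](c2ccccc2)(c2ccccc2)C(C)(C)C)[C@@H](c2ccc(OCc4ccccc4)c(OC)c2)O3)CO1 | intermediate
28 | 4‑bromo‑2‑methoxyphenol | COc1cc(Br)ccc1O | starting material
29 | ethyl 2‑(4‑bromo‑2‑methoxyphenoxy)acetate | CCOC(=O)COc1ccc(Br)cc1OC | intermediate
30 | 2‑(4‑bromo‑2‑methoxyphenoxy)acetic acid | OC(=O)COc1ccc(Br)cc1OC | intermediate
31 | mixed anhydride of 30 with pivalic acid | CC(C)(C)C(=O)OC(=O)COc1ccc(Br)cc1OC | intermediate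
32 | (R)‑4‑benzyl‑3‑[2‑(4‑bromo‑2‑methoxyphenoxy)acetyl]oxazolidin‑2‑one | O=C1OC[C@@H](Cc2ccccc2)N1C(=O)COc1ccc(Br)cc1OC | intermediate
33 | Z‑dibutylboron enolate of 32 | CCCCB(CCCC)O/C(=C\Oc1ccc(Br)cc1OC)N1[C@H](Cc2ccccc2)COC1=O | intermediate
34 | (R)‑4‑benzyl‑3‑{(2R,3S)‑3‑[4‑(benzyloxy)‑3‑methoxyphenyl]‑2‑(4‑bromo‑2‑methoxyphenoxy)‑3‑hydroxypropanoyl}oxazolidin‑2‑one | COc1cc([C@H](O)[C@H](C(=O)N2[C@H](Cc3ccccc3)COC2=O)Oc2ccc(Br)cc2OC)ccc1OCc1ccccc1 | intermediate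
35 | (1S,2S)‑1‑[4‑(benzyloxy)‑3‑methoxyphenyl]‑2‑(4‑bromo‑2‑methoxyphenoxy)propane‑1,3‑diol | COc1cc([C@H](O)[C@H](CO)Oc2ccc(Br)cc2OC)ccc1OCc1ccccc1 | intermediate
36 | (1S,2S)‑1‑[4‑(benzyloxy)‑3‑methoxyphenyl]‑2‑(4‑bromo‑2‑methoxyphenoxy)‑3‑[(tert‑butyldimethylsilyl)oxy]propan‑1‑ol | COc1cc([C@H](O)[C@H](CO[Si](C)(C)C(C)(C)C)Oc2ccc(Br)cc2OC)ccc1OCc1ccccc1 | intermediate
37 | (1R,2S)‑1‑[4‑(benzyloxy)‑3‑methoxyphenyl]‑2‑(4‑bromo‑2‑methoxyphenoxy)‑3‑[(tert‑butyldimethylsilyl)oxy]propyl 4‑nitrobenzoate | COc1cc([C@@H](OC(=O)c2ccc(cc2)[N+](=O)[O-])[C@H](CO[Si](C)(C)C(C)(C)C)Oc2ccc(Br)cc2OC)ccc1OCc1ccccc1 | intermediate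
38 | (1R,2S)‑1‑[4‑(benzyloxy)‑3‑methoxyphenyl]‑2‑(4‑bromo‑2‑methoxyphenoxy)‑3‑[(tert‑butyldimethylsilyl)oxy]propan‑1‑ol | COc1cc([C@@H](O)[C@H](CO[Si](C)(C)C(C)(C)C)Oc2ccc(Br)cc2OC)ccc1OCc1ccccc1 | intermediate
39 | ETH 4‑bromo‑2‑methoxyphenyl ether (bis‑TBS ether of the erythro diol) | COc1cc([C@@H](O[Si](C)(C)C(C)(C)C)[C@H](CO[Si](C)(C)C(C)(C)C)Oc2ccc(Br)cc2OC)ccc1OCc1ccccc1 | intermediate
40 | aryllithium from 39 | COc1cc([C@@H](O[Si](C)(C)C(C)(C)C)[C@H](CO[Si](C)(C)C(C)(C)C)Oc2ccc([Li])cc2OC)ccc1OCc1ccccc1 | intermediate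
41 | 3‑methoxy‑4‑(ETH‑oxy)benzaldehyde | COc1cc([C@@H](O[Si](C)(C)C(C)(C)C)[C@H](CO[Si](C)(C)C(C)(C)C)Oc2ccc(C=O)cc2OC)ccc1OCc1ccccc1 | intermediate
42 | lithium enolate of 27 | [Li+].[O-]C1=C[C@@H](Cc2cc(OC)c3c(c2)[C@H](CO[Si](c2ccccc2)(c2ccccc2)C(C)(C)C)[C@@H](c2ccc(OCc4ccccc4)c(OC)c2)O3)CO1 | intermediate
43 | (3S,4R)‑4‑(DBF‑methyl)‑3‑{hydroxy[3‑methoxy‑4‑(ETH‑oxy)phenyl]methyl}dihydrofuran‑2(3H)‑one (carbinol epimers) | COc1cc([C@@H](O[Si](C)(C)C(C)(C)C)[C@H](CO[Si](C)(C)C(C)(C)C)Oc2ccc(C(O)[C@H]3C(=O)OC[C@@H]3Cc3cc(OC)c4c(c3)[C@H](CO[Si](c3ccccc3)(c3ccccc3)C(C)(C)C)[C@@H](c3ccc(OCc5ccccc5)c(OC)c3)O4)cc2OC)ccc1OCc1ccccc1 | intermediate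
44 | O‑phenyl thionocarbonate of 43 | COc1cc([C@@H](O[Si](C)(C)C(C)(C)C)[C@H](CO[Si](C)(C)C(C)(C)C)Oc2ccc(C(OC(=S)Oc3ccccc3)[C@H]3C(=O)OC[C@@H]3Cc3cc(OC)c4c(c3)[C@H](CO[Si](c3ccccc3)(c3ccccc3)C(C)(C)C)[C@@H](c3ccc(OCc5ccccc5)c(OC)c3)O4)cc2OC)ccc1OCc1ccccc1 | intermediate
45 | (3R,4R)‑4‑(DBF‑methyl)‑3‑[3‑methoxy‑4‑(ETH‑oxy)benzyl]dihydrofuran‑2(3H)‑one | COc1cc([C@@H](O[Si](C)(C)C(C)(C)C)[C@H](CO[Si](C)(C)C(C)(C)C)Oc2ccc(C[C@H]3C(=O)OC[C@@H]3Cc3cc(OC)c4c(c3)[C@H](CO[Si](c3ccccc3)(c3ccccc3)C(C)(C)C)[C@@H](c3ccc(OCc5ccccc5)c(OC)c3)O4)cc2OC)ccc1OCc1ccccc1 | intermediate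
46 | bis(O‑benzyl) ether of the target (both phenols benzylated, three hydroxyls free) | COc1cc([C@@H](O)[C@H](CO)Oc2ccc(C[C@H]3C(=O)OC[C@@H]3Cc3cc(OC)c4c(c3)[C@H](CO)[C@@H](c3ccc(OCc5ccccc5)c(OC)c3)O4)cc2OC)ccc1OCc1ccccc1 | intermediate
47 | CNP0298853.1 | COc1cc([C@@H](O)[C@H](CO)Oc2ccc(C[C@H]3C(=O)OC[C@@H]3Cc3cc(OC)c4c(c3)[C@H](CO)[C@@H](c3ccc(O)c(OC)c3)O4)cc2OC)ccc1O | target

## Totals and weak points

Total step count: 32.
Longest linear sequence: 21 steps (steps 1–13, 15–17, 28–32, from compound 1).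

Step 9 (acid‑mediated ring closure). The benzylic cation can eliminate to a stilbene or oligomerise, and the trans preference is not enforced by an SN2 event. The fallback sets out from 12 and comes back at 15 by a stereospecific double inversion. Selective silylation of the primary hydroxyl (TBDPSCl, imidazole) gives (1S,2R)‑2‑[2‑(allyloxy)‑5‑bromo‑3‑methoxyphenyl]‑1‑[4‑(benzyloxy)‑3‑methoxyphenyl]‑3‑[(tert‑butyldiphenylsilyl)oxy]propan‑1‑ol F1. Mitsunobu esterification (4‑nitrobenzoic acid, PPh3, DIAD) inverts the carbinol to the (1R,2R) 4‑nitrobenzoate F2. Methanolysis (K2CO3, MeOH) gives the (1R,2R) alcohol F3, and Pd(PPh3)4/morpholine frees the (1R,2R) phenol F4. An intramolecular Mitsunobu etherification (PPh3, DIAD, THF) then closes the ring with a second inversion and gives 15 directly.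

Step 24 (Mitsunobu inversion at an electron‑rich benzylic carbinol). Partial ionisation would erode the inversion, and elimination is possible. The fallback sets out from 36 and comes back at 38. Dess–Martin oxidation (NaHCO3‑buffered) gives (S)‑1‑[4‑(benzyloxy)‑3‑methoxyphenyl]‑2‑(4‑bromo‑2‑methoxyphenoxy)‑3‑[(tert‑butyldimethylsilyl)oxy]propan‑1‑one F5. Chelation‑controlled reduction with Zn(BH4)2 in Et2O at −30 °C (Cram chelate between the ketone and the α‑aryloxy oxygen) then delivers hydride to give the erythro alcohol 38.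

Step 29 (thioacylation of the β‑hydroxy lactone, with the radical step 30). Base‑induced elimination to the benzylidene lactone or retro‑aldol can compete, and a benzylic thionocarbonate can rearrange on heating. The fallback sets out from 41 and comes back at 45, replacing the aldol and deoxygenation by a direct alkylation. NaBH4 reduces 41 to [3‑methoxy‑4‑(ETH‑oxy)phenyl]methanol F6, and CBr4/PPh3 converts it to 4‑(bromomethyl)‑2‑methoxy‑1‑(ETH‑oxy)benzene F7. The lithium enolate 42 (from 27, LDA, THF/DMPU, −78 °C) is then alkylated by F7 anti to the C4 substituent and gives 45.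

## Further compounds

F1 | step 9 | (1S,2R)‑2‑[2‑(allyloxy)‑5‑bromo‑3‑methoxyphenyl]‑1‑[4‑(benzyloxy)‑3‑methoxyphenyl]‑3‑[(tert‑butyldiphenylsilyl)oxy]propan‑1‑ol | CC(C)(C)[Si](c1ccccc1)(c1ccccc1)OC[C@@H](c1cc(Br)cc(OC)c1OCC=C)[C@H](O)c1ccc(OCc2ccccc2)c(OC)c1
F2 | step 9 | (1R,2R)‑2‑[2‑(allyloxy)‑5‑bromo‑3‑methoxyphenyl]‑1‑[4‑(benzyloxy)‑3‑methoxyphenyl]‑3‑[(tert‑butyldiphenylsilyl)oxy]propyl 4‑nitrobenzoate | CC(C)(C)[Si](c1ccccc1)(c1ccccc1)OC[C@@H](c1cc(Br)cc(OC)c1OCC=C)[C@@H](OC(=O)c1ccc(cc1)[N+](=O)[O-])c1ccc(OCc2ccccc2)c(OC)c1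
F3 | step 9 | (1R,2R)‑2‑[2‑(allyloxy)‑5‑bromo‑3‑methoxyphenyl]‑1‑[4‑(benzyloxy)‑3‑methoxyphenyl]‑3‑[(tert‑butyldiphenylsilyl)oxy]propan‑1‑ol | CC(C)(C)[Si](c1ccccc1)(c1ccccc1)OC[C@@H](c1cc(Br)cc(OC)c1OCC=C)[C@@H](O)c1ccc(OCc2ccccc2)c(OC)c1
F4 | step 9 | (1R,2R)‑1‑[4‑(benzyloxy)‑3‑methoxyphenyl]‑2‑(5‑bromo‑2‑hydroxy‑3‑methoxyphenyl)‑3‑[(tert‑butyldiphenylsilyl)oxy]propan‑1‑ol | CC(C)(C)[Si](c1ccccc1)(c1ccccc1)OC[C@@H](c1cc(Br)cc(OC)c1O)[C@@H](O)c1ccc(OCc2ccccc2)c(OC)c1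
F5 | step 24 | (S)‑1‑[4‑(benzyloxy)‑3‑methoxyphenyl]‑2‑(4‑bromo‑2‑methoxyphenoxy)‑3‑[(tert‑butyldimethylsilyl)oxy]propan‑1‑one | COc1cc(C(=O)[C@H](CO[Si](C)(C)C(C)(C)C)Oc2ccc(Br)cc2OC)ccc1OCc1ccccc1
F6 | step 29 | [3‑methoxy‑4‑(ETH‑oxy)phenyl]methanol | COc1cc([C@@H](O[Si](C)(C)C(C)(C)C)[C@H](CO[Si](C)(C)C(C)(C)C)Oc2ccc(CO)cc2OC)ccc1OCc1ccccc1
F7 | step 29 | 4‑(bromomethyl)‑2‑methoxy‑1‑(ETH‑oxy)benzene | COc1cc([C@@H](O[Si](C)(C)C(C)(C)C)[C@H](CO[Si](C)(C)C(C)(C)C)Oc2ccc(CBr)cc2OC)ccc1OCc1ccccc1
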